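## Structural features

Compound 23 is an achiral depside. Its two benzene rings are linked only by an aryl ester, so there are no stereocentres, adjacent or otherwise, and every selectivity question is regiochemical or chemoselective. Ring A, the acyl half, has the ester carbonyl on C1, methoxy on C2, a free hydroxyl on C4 and propyl on C6, so the carbonyl is flanked on both sides. Ring B, the phenolic half, is a benzoic acid with the carboxyl on C1, oxygen on C2, C3 and C4, and propyl on C6. The depside oxygen is the middle one, O3, and its neighbours O2 and O4 are free phenols.

Three groups are fragile. The aryl ester can solvolyse, or its acyl group can shift under base from O3 to O2 or O4. The electron-rich salicylic acid decarboxylates on heating or in acid. The trioxygenated ring B oxidises in basic air. The acid and all phenols should therefore appear only in the last step, under neutral conditions.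

The real difficulties are three:
- The two ring A oxygens must be told apart, with the methyl on the less reactive O2 next to the carbonyl.
- The contiguous O2–O3–O4 array of ring B must be built with only O3 free at the coupling.
- A di-ortho-substituted acid must be esterified with a di-ortho-flanked phenol.

The key step uses the 1,3-relation of O2 and O4 and the vicinal C1-carbonyl/C6-propyl pair of ring A. Atoms C2–C3–C4–C5 correspond to a four-carbon diene, with a ketene-acetal carbon at C2 and a silyl enol ether carbon at C4. Atoms C1 and C6 correspond to the two alkyne carbons of a 2-alkynoate.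

## Logic of the disconnections

**23 ⇒ 22.** Four O–benzyl bonds are restored: on O4 of ring A, on O2 and O4 of ring B, and on the carboxyl oxygen. The cut is made here because one neutral reductive operation can release all acidic groups at once. This avoids base (acyl shift) and heat or acid (decarboxylation). Every reactive OH is then silent in all earlier steps. The forward step must remove all four groups under one set of conditions and leave the aryl ester alone.

**22 ⇒ 10 + 20.** The acyl C–O3 bond is cut. It is the only bond between the rings, and cutting it gives two halves of similar size, so the plan becomes convergent. The forward step needs a small, very electrophilic acyl donor (21). It also needs a partner, 20, that shows a single hydroxyl and has its own carboxyl masked.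

**10 ⇒ 9 ⇒ 8.** These are functional-group changes only: the ester O–methyl bond is restored and the O4–benzyl bond is removed. O4 must be capped, because an unhindered phenol would acylate faster than O3 of 20. This leads back to the direct product of ring construction. The hindered ester must be cleaved under conditions that spare both ethers.

**8 ⇒ 4 + 5.** Ring A bonds C1–C2 and C5–C6 are cut. An aromatic ring with four different substituents becomes two open-chain pieces. The methyl on O2 and the free O4 are already distinguished by the kind of oxygen carried on the diene. The forward step needs one orientation of addition, followed by loss of one methoxy group together with a C5 hydrogen and removal of silicon.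

**4 ⇒ 3 ⇒ 1 + 2.** The O–Si bond is cut first, then the bond between the future ring A atoms C3 and C4. This leads to two very simple purchasable pieces. 3 can enolise in only one direction, which secures the position of the silyl enol ether. The forward steps must be run and worked up without water.

**20 ⇒ 17.** The C3–O bond is exchanged for a C3–I bond. Iodine serves as a placeholder for O3: it is inert to formylation, oxidation and alkylation, so no separate protecting group for O3 is needed. The forward step needs a halogen–metal exchange that tolerates a shielded ester, followed by ipso-oxygenation.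

**17 ⇒ 16 ⇒ 15 ⇒ 13.** The carboxyl O–benzyl bond is cut, the oxidation level is lowered, and then the bond from ring B C1 to its exocyclic carbon is cut. 13 is symmetrical and its two ring hydrogens are equivalent, so one-carbon introduction can give only one isomer. The forward electrophilic substitution must not disturb the C–I bond.

**13 ⇒ 12 ⇒ 11.** The two O–benzyl bonds are cut, then the C–I bond. This leads to a purchasable resorcinol that already carries the propyl chain. The forward iodination must go to the carbon between the two oxygens and not beside the propyl group.

## Other disconnections considered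

**Alternative 1:**
- *Cut and forward step.* The cut removes the ring B C6–propyl and C1–carboxyl bonds and leads to the symmetrical 2-(benzyloxy)-5-bromo-1,3-bis(methoxymethoxy)benzene A1. A hindered lithium amide would metalate A1 next to the halogen and expel halide to give 4-(benzyloxy)-3,5-bis(methoxymethoxy)-1,2-didehydrobenzene A2. A propyl Grignard reagent would add at the aryne carbon remote from the acetal oxygen. Carboxylation of the resulting ortho-alkoxy arylmagnesium would give 3-(benzyloxy)-2,4-bis(methoxymethoxy)-6-propylbenzoic acid A3.
- *In its favour.* Two C–C bonds form in one flask. The symmetry of A1 allows only one aryne. The inductive pull of the neighbouring alkoxy group steers the nucleophile to the correct carbon. O3 is present from the start, so no halogen-to-oxygen exchange is needed. On these points it is better than steps 8–11.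
- *Against it.* The amide base can itself add to A2. A Grignard reagent with β-hydrogens can reduce instead of add. A crowded arylmagnesium has to be carboxylated. A1 is not purchasable and needs a differentiated trihydroxyarene built over several steps.
- *Structure.* A3 carries three kinds of protecting group. The benzyl on O3 must be hydrogenolysed before coupling, which rules out a benzyl ester. The acetals need an acidic final stage on a decarboxylation-prone acid.
- *Mechanism.* A one-pot sequence of three organometallic events stands against stepwise, individually standard reactions.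
- *Step economy.* The key step is shorter than its counterpart here, but the preparation of A1 and the two-stage deprotection use up that gain. It also leaves the ring A oxygen problem untouched, so it could only replace the ring B branch.

**Alternative 2:**
- *Cut and forward step.* The cut is the ring A C1–C6 bond and leads to benzyl 2,4-bis(benzyloxy)-6-propyl-3-[(3,5,7-trioxodecanoyl)oxy]benzoate A4. Mild base would add chain C2 to the C7 ketone, and acid would dehydrate. The product would be benzyl 2,4-bis(benzyloxy)-3-[(2,4-dihydroxy-6-propylbenzoyl)oxy]-6-propylbenzoate A5.
- *In its favour.* The ester to O3 of 20 is made while the acyl chain is still unhindered, for example by trapping an acylketene. This handles the crowded coupling better than step 12. Ring A also comes from simple acyclic carbonyl chemistry.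
- *Against it.* A5 has both ring A oxygens free, whereas 23 needs methyl on O2. O2 is chelated to the ester carbonyl and is the less reactive of the two. O4 would therefore have to be benzylated first and O2 methylated afterwards, which returns to 22 after two more steps under basic conditions. In A4 the aryl ester is an activated ester. Attack of a chain enol oxygen or of chain C6 on C1 would expel the phenoxide of 20 and give pyrone- or acylphloroglucinol-type products. A4 would also be a mixture of tautomers that is hard to purify.
- *Structure.* The chosen cycloaddition delivers the oxygen pattern of ring A directly; the aldol route does not.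
- *Mechanism.* One of several possible cyclisation modes of a polyketide chain has to be selected, whereas the cycloaddition has a single polarity-matched orientation.
- *Step economy.* The two plans are about equal. What the aldol route saves at the ester bond it spends on differentiating O2 from O4.

**Alternative 3:**
- *Cut and forward step.* The cuts are the ring B C1–C6 and C2–C3 bonds. They lead to (E)-2-oxohept-3-en-1-yl 4-(benzyloxy)-2-methoxy-6-propylbenzoate A6 and dibenzyl malonate A7. The anion of A7 would add to the β carbon of A6, and the enolate at the acyloxy-bearing carbon would then attack one malonate ester group. This would give racemic benzyl trans-3-{[4-(benzyloxy)-2-methoxy-6-propylbenzoyl]oxy}-4-hydroxy-2-oxo-6-propylcyclohex-3-ene-1-carboxylate A8. Dehydrogenation would lead to benzyl 3-{[4-(benzyloxy)-2-methoxy-6-propylbenzoyl]oxy}-2,4-dihydroxy-6-propylbenzoate A9, and hydrogenolysis to 23.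
- *In its favour.* The ester is formed on a primary carbinol instead of a flanked phenol. O2 and O4 never need protection. O3 is present from the outset. The two stereocentres of A8 are erased on aromatisation and need no control. On all these points it is better than steps 6–12.
- *Against it.* An α-acyloxy ketone has to survive an alkoxide medium without acyl cleavage or transfer. A8 is the monoester of an enediol, in which a shift of the acyl group to the neighbouring enol oxygen is easy and would scramble O3 with O2 or O4. The extra oxidation needs a halogen- or quinone-type reagent in the presence of the electron-rich ring A and benzyl ethers. The β-keto ester can lose its carboxyl group.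
- *Structure.* It still requires 10, so it does not replace the chosen ring A construction.
- *Mechanism.* A Michael–Dieckmann cascade plus a separate dehydrogenation stands against substitutions on a preformed arene.
- *Step economy.* It could be shorter than the chosen ring B branch. That advantage rests on the two least predictable operations, the survival of the ester and a selective aromatisation.

Key step: step 3

Remark on the chemistry: during the coupling ring B carries a benzyl ester on its carboxyl group as well as benzyl ethers on O2 and O4, because a free acid would be activated alongside 10; compounds 1, 2, 5 and 11 are taken as purchasable.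

## Steps

Step 1
Reactants: 1 1,1-dimethoxyethene; 2 acetyl chloride
Product: 3 4,4-dimethoxybut-3-en-2-one
Conditions: Et3N, Et2O, 0 °C → rt
Reagents that add atoms: none
Why: C-acylation of a ketene acetal: the electron-rich CH2 terminus of 1 attacks the acid chloride and the amine takes the proton from the dimethoxycarbenium intermediate, giving the conjugated push–pull enone.

Step 2
Reactants: 3 4,4-dimethoxybut-3-en-2-one
Product: 4 1,1-dimethoxy-3-(trimethylsilyloxy)buta-1,3-diene
Conditions: TMSOTf, Et3N, Et2O, 0 °C
Reagents that add atoms: trimethylsilyl trifluoromethanesulfonate C[Si](C)(C)OS(=O)(=O)C(F)(F)F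
Why: Soft enolisation to a silyl enol ether: O-silylation gives a cation stabilised by both methoxy groups, and only the methyl group has removable α-protons, so a single cross-conjugated diene can form; phase separation and distillation without water protect the labile product.

Step 3
Reactants: 4 1,1-dimethoxy-3-(trimethylsilyloxy)buta-1,3-diene; 5 methyl hex-2-ynoate
Product: 8 methyl 4-hydroxy-2-methoxy-6-propylbenzoate, via cycloadduct ketal 6 (not isolated), via aryl silyl ether 7 (not isolated)
Conditions: 4 (2 equiv), neat, 130 °C, sealed tube, Ar; then 1 M HCl, THF, rt
Reagents that add atoms: none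
Why: This is a normal-electron-demand Diels–Alder benzannulation, the known reaction type of 1,1-dialkoxy-3-silyloxybutadienes with propiolates and 2-alkynoates. Bond formation should be strongly asynchronous: the CH2 terminus of 4, which receives the push of all three oxygens, bonds first to the β carbon of 5 (ring A C5–C6), and the developing allenolate then closes onto the dimethoxy-substituted carbon (C1–C2). Ring A is thus closed in an intermolecular [4+2] mode, both new bonds joining the two components, to give the 1,4-cyclohexadiene ketal 6. In 6 the C5 methylene and the C2 ketal stand in a 1,4-relation, so thermal loss of methanol, driven by aromaticity, gives 7. Dilute acid then cleaves the O–Si bond, finishes any incomplete elimination and hydrolyses surplus 4 to water-soluble material. No stereocentre is formed. The only selectivity needed is regiochemical, and it is secured by matching the most nucleophilic diene terminus with the most electrophilic alkyne carbon, which puts methoxy next to the ester and propyl on its other side. The β-propyl group slows the dienophile and the inward methoxy group disfavours the s-cis diene, hence no solvent, excess 4 and heat.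

Step 4
Reactants: 8 methyl 4-hydroxy-2-methoxy-6-propylbenzoate
Product: 9 methyl 4-(benzyloxy)-2-methoxy-6-propylbenzoate
Conditions: BnBr, K2CO3, acetone, reflux
Reagents that add atoms: benzyl bromide BrCc1ccccc1
Why: Williamson ether synthesis on the single, unhindered phenol; the ester and the methyl ether are inert to carbonate.

Step 5
Reactants: 9 methyl 4-(benzyloxy)-2-methoxy-6-propylbenzoate
Product: 10 4-(benzyloxy)-2-methoxy-6-propylbenzoic acid
Conditions: KOH, DMSO–H2O, 100 °C; then aq. HCl, 0 °C
Reagents that add atoms: potassium hydroxide [K+].[OH-]
Why: Saponification of a di-ortho-substituted benzoate, which needs poorly solvated hydroxide in hot aqueous DMSO; aryl methyl and benzyl ethers do not react with hydroxide, and cold acidification keeps the electron-rich acid from decarboxylating.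

Step 6
Reactants: 11 5-propylbenzene-1,3-diol
Product: 12 2-iodo-5-propylbenzene-1,3-diol
Conditions: I2, NaHCO3, THF–H2O, 0 °C → rt
Reagents that add atoms: iodine II
Why: Electrophilic iodination of a resorcinol in bicarbonate buffer, the known entry to 2-iodoresorcinols: under acid-free, kinetically controlled conditions the carbon between the two oxygens is the most nucleophilic, and here C4 and C6 are additionally shielded by the propyl group.

Step 7
Reactants: 12 2-iodo-5-propylbenzene-1,3-diol
Product: 13 1,3-bis(benzyloxy)-2-iodo-5-propylbenzene
Conditions: BnBr, K2CO3, DMF, rt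
Reagents that add atoms: benzyl bromide BrCc1ccccc1
Why: Double Williamson ether synthesis; the aryl iodide is inert to carbonate and the product keeps its mirror symmetry.

Step 8
Reactants: 13 1,3-bis(benzyloxy)-2-iodo-5-propylbenzene
Product: 15 2,4-bis(benzyloxy)-3-iodo-6-propylbenzaldehyde, via aryl iminium chloride 14 (not isolated)
Conditions: POCl3, DMF, 0 → 70 °C; then ice-water
Reagents that add atoms: N,N-dimethylformamide CN(C)C=O; water O
Why: Vilsmeier–Haack formylation: the two ring hydrogens of 13 are equivalent, each ortho to one and para to the other benzyloxy group, so only one aldehyde can form; the phenyl rings of the benzyl groups are not activated, and 14 is hydrolysed on work-up.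

Step 9
Reactants: 15 2,4-bis(benzyloxy)-3-iodo-6-propylbenzaldehyde
Product: 16 2,4-bis(benzyloxy)-3-iodo-6-propylbenzoic acid
Conditions: NaClO2, NaH2PO4, 2-methylbut-2-ene, t-BuOH–THF–H2O, rt
Reagents that add atoms: sodium chlorite [Na+].[O-]Cl=O
Why: Pinnick oxidation, which tolerates hindered aromatic aldehydes, aryl iodides and benzyl ethers; the alkene scavenger intercepts hypochlorous acid before it can chlorinate the electron-rich ring.

Step 10
Reactants: 16 2,4-bis(benzyloxy)-3-iodo-6-propylbenzoic acid
Product: 17 benzyl 2,4-bis(benzyloxy)-3-iodo-6-propylbenzoate
Conditions: BnBr, K2CO3, DMF, rt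
Reagents that add atoms: benzyl bromide BrCc1ccccc1
Why: SN2 O-alkylation of the carboxylate; the new bond forms at the benzylic carbon of the reagent, so crowding around the carbonyl does not matter.

Step 11
Reactants: 17 benzyl 2,4-bis(benzyloxy)-3-iodo-6-propylbenzoate
Product: 20 benzyl 2,4-bis(benzyloxy)-3-hydroxy-6-propylbenzoate, via arylmagnesium chloride 18 (not isolated), via dimethyl arylboronate 19 (not isolated)
Conditions: i-PrMgCl·LiCl, THF, −25 °C; B(OMe)3, −25 °C → rt; 30% aq. H2O2, 0 °C → rt
Reagents that add atoms: hydrogen peroxide OO
Why: Iodine–magnesium exchange with the turbo-Grignard reagent, assisted by the two chelating ortho oxygens, should be faster at low temperature than addition to the di-ortho-shielded ester and avoids the strong bases that deprotonate benzyl ethers; borylation and peroxide oxidation (1,2-shift of aryl from boron to oxygen) then place oxygen exactly where iodine stood.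

Step 12
Reactants: 10 4-(benzyloxy)-2-methoxy-6-propylbenzoic acid; 20 benzyl 2,4-bis(benzyloxy)-3-hydroxy-6-propylbenzoate
Product: 22 benzyl 2,4-bis(benzyloxy)-3-{[4-(benzyloxy)-2-methoxy-6-propylbenzoyl]oxy}-6-propylbenzoate, via mixed trifluoroacetic anhydride 21 (not isolated)
Conditions: (CF3CO)2O, toluene, rt
Reagents that add atoms: none
Why: Mixed-anhydride esterification as commonly used for depsides: 21 tends to ionise toward a linear acylium ion stabilised by the 2-methoxy and 4-benzyloxy groups, an electrophile slim enough to reach the flanked O3; 20 offers one hydroxyl only and has no free acid to be activated.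

Step 13
Reactants: 22 benzyl 2,4-bis(benzyloxy)-3-{[4-(benzyloxy)-2-methoxy-6-propylbenzoyl]oxy}-6-propylbenzoate
Product: 23 2,4-dihydroxy-3-[(4-hydroxy-2-methoxy-6-propylbenzoyl)oxy]-6-propylbenzoic acid
Conditions: H2 (1 atm), 10% Pd/C, EtOAc, rt
Reagents that add atoms: none
Why: Catalytic hydrogenolysis removes the three benzyl ethers and the benzyl ester in one neutral operation; the aryl ester, the methyl ether and the arenes are not reduced, and the absence of base, acid and heat guards against acyl migration and decarboxylation.

## Compound list

1 | 1,1-dimethoxyethene | C=C(OC)OC | starting material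
2 | acetyl chloride | CC(=O)Cl | starting material
3 | 4,4-dimethoxybut-3-en-2-one | CC(=O)C=C(OC)OC | intermediate
4 | 1,1-dimethoxy-3-(trimethylsilyloxy)buta-1,3-diene | COC(OC)=CC(=C)O[Si](C)(C)C | intermediate
5 | methyl hex-2-ynoate | CCCC#CC(=O)OC | starting material
6 | methyl 6,6-dimethoxy-2-propyl-4-(trimethylsilyloxy)cyclohexa-1,4-diene-1-carboxylate | CCCC1=C(C(=O)OC)C(OC)(OC)C=C(O[Si](C)(C)C)C1 | intermediate
7 | methyl 2-methoxy-6-propyl-4-(trimethylsilyloxy)benzoate | CCCc1cc(O[Si](C)(C)C)cc(OC)c1C(=O)OC | intermediate
8 | methyl 4-hydroxy-2-methoxy-6-propylbenzoate | CCCc1cc(O)cc(OC)c1C(=O)OC | intermediate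
9 | methyl 4-(benzyloxy)-2-methoxy-6-propylbenzoate | CCCc1cc(OCc2ccccc2)cc(OC)c1C(=O)OC | intermediate
10 | 4-(benzyloxy)-2-methoxy-6-propylbenzoic acid | CCCc1cc(OCc2ccccc2)cc(OC)c1C(=O)O | intermediate
11 | 5-propylbenzene-1,3-diol | CCCc1cc(O)cc(O)c1 | starting material
12 | 2-iodo-5-propylbenzene-1,3-diol | CCCc1cc(O)c(I)c(O)c1 | intermediate
13 | 1,3-bis(benzyloxy)-2-iodo-5-propylbenzene | CCCc1cc(OCc2ccccc2)c(I)c(OCc2ccccc2)c1 | intermediate
14 | N-{[2,4-bis(benzyloxy)-3-iodo-6-propylphenyl]methylidene}-N-methylmethanaminium chloride | CCCc1cc(OCc2ccccc2)c(I)c(OCc2ccccc2)c1C=[N+](C)C.[Cl-] | intermediate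
15 | 2,4-bis(benzyloxy)-3-iodo-6-propylbenzaldehyde | CCCc1cc(OCc2ccccc2)c(I)c(OCc2ccccc2)c1C=O | intermediate
16 | 2,4-bis(benzyloxy)-3-iodo-6-propylbenzoic acid | CCCc1cc(OCc2ccccc2)c(I)c(OCc2ccccc2)c1C(=O)O | intermediate
17 | benzyl 2,4-bis(benzyloxy)-3-iodo-6-propylbenzoate | CCCc1cc(OCc2ccccc2)c(I)c(OCc2ccccc2)c1C(=O)OCc1ccccc1 | intermediate
18 | {2,6-bis(benzyloxy)-3-[(benzyloxy)carbonyl]-4-propylphenyl}magnesium chloride | CCCc1cc(OCc2ccccc2)c([Mg]Cl)c(OCc2ccccc2)c1C(=O)OCc1ccccc1 | intermediate
19 | benzyl 2,4-bis(benzyloxy)-3-(dimethoxyboranyl)-6-propylbenzoate | CCCc1cc(OCc2ccccc2)c(B(OC)OC)c(OCc2ccccc2)c1C(=O)OCc1ccccc1 | intermediate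
20 | benzyl 2,4-bis(benzyloxy)-3-hydroxy-6-propylbenzoate | CCCc1cc(OCc2ccccc2)c(O)c(OCc2ccccc2)c1C(=O)OCc1ccccc1 | intermediate
21 | 4-(benzyloxy)-2-methoxy-6-propylbenzoic trifluoroacetic anhydride | CCCc1cc(OCc2ccccc2)cc(OC)c1C(=O)OC(=O)C(F)(F)F | intermediate
22 | benzyl 2,4-bis(benzyloxy)-3-{[4-(benzyloxy)-2-methoxy-6-propylbenzoyl]oxy}-6-propylbenzoate | CCCc1cc(OCc2ccccc2)cc(OC)c1C(=O)Oc1c(OCc2ccccc2)cc(CCC)c(C(=O)OCc2ccccc2)c1OCc1ccccc1 | intermediate
23 | 2,4-dihydroxy-3-[(4-hydroxy-2-methoxy-6-propylbenzoyl)oxy]-6-propylbenzoic acid | CCCc1cc(O)cc(OC)c1C(=O)Oc1c(O)cc(CCC)c(C(=O)O)c1O | target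

## Step count and least certain steps

Total step count: 13. Longest linear sequence: 8 steps (11 → 23, steps 6–13). The ring A branch contributes 7 steps (steps 1–5, 12 and 13).

**Step 3 (key step).** A β-alkyl alkynoate is a sluggish dienophile, so thermal decay, silyl transfer or adventitious hydrolysis of the diene may outrun the cycloaddition, and aromatisation may stop halfway.
Fallback, from 11 to 10, classical arene functionalisation in place of ring construction: Vilsmeier–Haack formylation of 11 should give 2,4-dihydroxy-6-propylbenzaldehyde F1. One equivalent of BnBr with K2CO3 in acetone should alkylate the non-chelated hydroxyl to give 4-(benzyloxy)-2-hydroxy-6-propylbenzaldehyde F2. MeI with K2CO3 in DMF should then methylate the chelated hydroxyl to give 4-(benzyloxy)-2-methoxy-6-propylbenzaldehyde F3. Pinnick oxidation rejoins the route at 10.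

**Step 1.** The ketene acetal may polymerise, or the amine may divert the acid chloride into ketene and its dimer, because both partners are very reactive and volatile.
Fallback, from 2 to 3: AlCl3-promoted acylation of 1,1-dichloroethene with 2, followed by loss of hydrogen chloride, should give 4,4-dichlorobut-3-en-2-one F4. Twofold addition–elimination with NaOMe in MeOH replaces both chlorines and rejoins the route at 3.

**Step 6.** Iodination may occur beside the propyl group, go on to polyiodination, or be followed by acid-induced migration of iodine, since all three free ring positions are activated.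
Fallback, from 11 to 13: 11 is benzylated first to 1,3-bis(benzyloxy)-5-propylbenzene F5. Directed ortho-metalation at the doubly flanked C2 (n-BuLi, TMEDA, Et2O, 0 °C, chosen to hold back benzylic deprotonation) with an iodine quench rejoins the route at 13.

**Step 8.** The medium is acidic and electrophilic, and the iodine-bearing carbon is the most electron-rich one. Ipso attack with loss or migration of iodine, or slow conversion at the crowded site, may therefore interfere.
Fallback, from 11 to 15, with the order of events reversed: formylation of 11 gives 2,4-dihydroxy-6-propylbenzaldehyde F1. Bicarbonate-buffered iodination between the two oxygens should give 2,4-dihydroxy-3-iodo-6-propylbenzaldehyde F6. Double benzylation (BnBr, K2CO3, DMF) rejoins the route at 15.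

**Step 11.** Four processes may interfere: incomplete exchange on a flanked, alkoxy-rich iodide, protonation of the arylmagnesium (net deiodination), attack on the ester, or over-oxidation of the electron-rich phenol by surplus peroxide.
Fallback, from 17 to 20, with palladium catalysis in place of a polar organometallic: Miyaura borylation (bis(pinacolato)diboron, PdCl2(dppf), KOAc, dioxane, 90 °C) should give benzyl 2,4-bis(benzyloxy)-6-propyl-3-(4,4,5,5-tetramethyl-1,3,2-dioxaborolan-2-yl)benzoate F7. Oxidation with NaBO3·4H2O in THF–H2O rejoins the route at 20.

**Step 12.** O-acylation between two crowded partners may be so slow that other processes take over: trifluoroacetylation of the phenol, formation of the symmetrical anhydride, C-acylation at ring B C5, or acid-induced loss of a benzyl group.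
Fallback, from 20 and 4 to 23, with the ester formed before ring A exists: Steglich esterification of 20 with the unhindered hex-2-ynoic acid (DCC, DMAP, CH2Cl2) should give benzyl 2,4-bis(benzyloxy)-3-(hex-2-ynoyloxy)-6-propylbenzoate F8. Cycloaddition with 4 under the conditions of step 3, with the same acidic work-up, should give benzyl 2,4-bis(benzyloxy)-3-[(4-hydroxy-2-methoxy-6-propylbenzoyl)oxy]-6-propylbenzoate F9. Hydrogenolysis as in step 13 rejoins the route at 23.

## Further compounds

F1 | step 3 | 2,4-dihydroxy-6-propylbenzaldehyde | CCCc1cc(O)cc(O)c1C=O
F2 | step 3 | 4-(benzyloxy)-2-hydroxy-6-propylbenzaldehyde | CCCc1cc(OCc2ccccc2)cc(O)c1C=O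
F3 | step 3 | 4-(benzyloxy)-2-methoxy-6-propylbenzaldehyde | CCCc1cc(OCc2ccccc2)cc(OC)c1C=O
F4 | step 1 | 4,4-dichlorobut-3-en-2-one | CC(=O)C=C(Cl)Cl
F5 | step 6 | 1,3-bis(benzyloxy)-5-propylbenzene | CCCc1cc(OCc2ccccc2)cc(OCc2ccccc2)c1
F6 | step 8 | 2,4-dihydroxy-3-iodo-6-propylbenzaldehyde | CCCc1cc(O)c(I)c(O)c1C=O
F7 | step 11 | benzyl 2,4-bis(benzyloxy)-6-propyl-3-(4,4,5,5-tetramethyl-1,3,2-dioxaborolan-2-yl)benzoate | CCCc1cc(OCc2ccccc2)c(B2OC(C)(C)C(C)(C)O2)c(OCc2ccccc2)c1C(=O)OCc1ccccc1
F8 | step 12 | benzyl 2,4-bis(benzyloxy)-3-(hex-2-ynoyloxy)-6-propylbenzoate | CCCC#CC(=O)Oc1c(OCc2ccccc2)cc(CCC)c(C(=O)OCc2ccccc2)c1OCc1ccccc1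
F9 | step 12 | benzyl 2,4-bis(benzyloxy)-3-[(4-hydroxy-2-methoxy-6-propylbenzoyl)oxy]-6-propylbenzoate | CCCc1cc(O)cc(OC)c1C(=O)Oc1c(OCc2ccccc2)cc(CCC)c(C(=O)OCc2ccccc2)c1OCc1ccccc1
A1 | alternative 1 | 2-(benzyloxy)-5-bromo-1,3-bis(methoxymethoxy)benzene | COCOc1cc(Br)cc(OCOC)c1OCc1ccccc1
A2 | alternative 1 | 4-(benzyloxy)-3,5-bis(methoxymethoxy)-1,2-didehydrobenzene | C1#CC(OCOC)=C(OCc2ccccc2)C(OCOC)=C1
A3 | alternative 1 | 3-(benzyloxy)-2,4-bis(methoxymethoxy)-6-propylbenzoic acid | CCCc1cc(OCOC)c(OCc2ccccc2)c(OCOC)c1C(=O)O
A4 | alternative 2 | benzyl 2,4-bis(benzyloxy)-6-propyl-3-[(3,5,7-trioxodecanoyl)oxy]benzoate | CCCC(=O)CC(=O)CC(=O)CC(=O)Oc1c(OCc2ccccc2)cc(CCC)c(C(=O)OCc2ccccc2)c1OCc1ccccc1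
A5 | alternative 2 | benzyl 2,4-bis(benzyloxy)-3-[(2,4-dihydroxy-6-propylbenzoyl)oxy]-6-propylbenzoate | CCCc1cc(O)cc(O)c1C(=O)Oc1c(OCc2ccccc2)cc(CCC)c(C(=O)OCc2ccccc2)c1OCc1ccccc1
A6 | alternative 3 | (E)-2-oxohept-3-en-1-yl 4-(benzyloxy)-2-methoxy-6-propylbenzoate | CCC/C=C/C(=O)COC(=O)c1c(CCC)cc(OCc2ccccc2)cc1OC
A7 | alternative 3 | dibenzyl malonate | O=C(CC(=O)OCc1ccccc1)OCc1ccccc1
A8 | alternative 3 | benzyl trans-3-{[4-(benzyloxy)-2-methoxy-6-propylbenzoyl]oxy}-4-hydroxy-2-oxo-6-propylcyclohex-3-ene-1-carboxylate (racemic, enol form) | CCC[C@@H]1CC(O)=C(OC(=O)c2c(CCC)cc(OCc3ccccc3)cc2OC)C(=O)[C@H]1C(=O)OCc1ccccc1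
A9 | alternative 3 | benzyl 3-{[4-(benzyloxy)-2-methoxy-6-propylbenzoyl]oxy}-2,4-dihydroxy-6-propylbenzoate | CCCc1cc(OCc2ccccc2)cc(OC)c1C(=O)Oc1c(O)cc(CCC)c(C(=O)OCc2ccccc2)c1O
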